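**Retrosynthetic overview**
- Controlling feature: ring A of the flavone (C4a, C5, C6, C7, C8, C8a) is a phloroglucinol core. Its three oxygens have different fates: O1 in the pyranone, 5-OH peri to C4=O, and 7-OH. C8, which lies between C7 and C8a, carries the CH2 bridge to ring D.
- Last disconnections: the 5-O-ethyl ether and three benzyl ethers. Ring C (O1-C2 and C2-C3) then opens by retro-cyclodehydration and retro-Baker-Venkataraman to a 2-hydroxyaryl methoxymethyl ketone and benzoyl chloride (ring B).
- Ring A is cut at C5-C6 and C4a-C8a. This gives a Chan-type 1-methoxy-1,3-bis(silyloxy)diene bearing ring D-CH2 on its central carbon, and 4-ethoxy-1-methoxybut-3-yn-2-one.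
- The diene comes from methyl acetoacetate and a ring D aldehyde by Knoevenagel condensation, conjugate reduction and two silylations. Ring D comes from 2-methylphloroglucinol by acylation, para-O-methylation, formylation and benzylation.
- Ring order: D (bought aromatic, then decorated), A (cycloaddition), C (cyclodehydration). Ring B arrives with benzoyl chloride.

Key step: step 10

Notation: ArD = 2,4-bis(benzyloxy)-6-methoxy-5-methyl-3-(3-phenylpropanoyl)phenyl (ring D, bonded through C1). ArD-Si = the same ring with the 3-acyl group replaced by the (Z)-3-phenyl-1-(trimethylsilyloxy)prop-1-en-1-yl group. Ring A atoms carry flavone numbers.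

Assumption: the alkene geometries of 9, of the enoate part of 11 and of the ketene acetal part of 12 are uncontrolled and irrelevant because each is erased later; the ring D silyl enol ether is drawn Z, the usual result of soft enolisation of aryl alkyl ketones, and any E isomer would hydrolyse to the same ketone in step 10.

**Step 1**
Reactants: 1 2-methylphloroglucinol; 2 3-phenylpropanoyl chloride
Product: 3 1-(2,4,6-trihydroxy-3-methylphenyl)-3-phenylpropan-1-one
Conditions: AlCl3 (3.5 equiv), CH2Cl2-PhNO2, 0 °C; 2 added slowly last, then 40 °C; ice/2 M HCl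
Reagents that add atoms: none
Why: Friedel-Crafts C-acylation, in which the two open positions of 1 are equivalent, the first acyl group deactivates the ring against a second, and slow addition of 2 to the pre-formed aluminium phenoxide suppresses its self-cyclisation to indan-1-one.

**Step 2**
Reactants: 3 1-(2,4,6-trihydroxy-3-methylphenyl)-3-phenylpropan-1-one
Product: 4 1-(2,6-dihydroxy-4-methoxy-3-methylphenyl)-3-phenylpropan-1-one
Conditions: Me2SO4 (1.0 equiv), K2CO3 (1.1 equiv), acetone, reflux
Reagents that add atoms: dimethyl sulfate COS(=O)(=O)OC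
Why: Williamson-type O-methylation under weak base, in which the hydroxyl para to the ketone is the most acidic and the only one not hydrogen-bonded to the carbonyl, so one equivalent of reagent should react mainly there, as is usual for 2,4,6-trihydroxyaryl ketones.

**Step 3**
Reactants: 4 1-(2,6-dihydroxy-4-methoxy-3-methylphenyl)-3-phenylpropan-1-one
Product: 6 2,4-dihydroxy-6-methoxy-5-methyl-3-(3-phenylpropanoyl)benzaldehyde, via aryl chloromethyl methyl ether 5 (not isolated)
Conditions: Cl2CHOMe (1.5 equiv), TiCl4 (4 equiv), CH2Cl2, -10 °C to rt; then 1 M HCl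
Reagents that add atoms: dichloromethyl methyl ether COC(Cl)Cl; water O
Why: Rieche formylation at the only remaining aromatic C-H, which is ortho to a titanium-bound phenoxide and to the methoxy group, using a reagent that, unlike a Vilsmeier reagent, does not attack the alpha-methylene of a 2-hydroxyaryl ketone to build a 3-benzylchromone.

**Step 4**
Reactants: 6 2,4-dihydroxy-6-methoxy-5-methyl-3-(3-phenylpropanoyl)benzaldehyde
Product: 7 2,4-bis(benzyloxy)-6-methoxy-5-methyl-3-(3-phenylpropanoyl)benzaldehyde (ArD-CHO)
Conditions: BnBr (3 equiv), K2CO3 (3 equiv), DMF, 60 °C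
Reagents that add atoms: benzyl bromide BrCc1ccccc1
Why: Williamson etherification of two chelated hydroxyls, which needs DMF and heat, and which prevents coumarin formation in step 5 and removes the acidic protons that would quench the diene later.

**Step 5**
Reactants: 7 ArD-CHO; 8 methyl acetoacetate
Product: 9 methyl 2-acetyl-3-(ArD)prop-2-enoate (E/Z mixture)
Conditions: 8 (1.5 equiv), piperidine (0.2 equiv), AcOH (0.2 equiv), toluene, Dean-Stark, reflux
Reagents that add atoms: none
Why: Knoevenagel condensation through the piperidinium iminium ion, which is workable on 2,6-dialkoxybenzaldehydes, while the di-ortho-substituted ring D ketone is too hindered to condense.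

**Step 6**
Reactants: 9 methyl 2-acetyl-3-(ArD)prop-2-enoate
Product: 10 methyl 2-(ArD-methyl)-3-oxobutanoate (racemic, configurationally labile)
Conditions: Hantzsch ester (diethyl 2,6-dimethyl-1,4-dihydropyridine-3,5-dicarboxylate, 1.3 equiv), SiO2, toluene, 80 °C, dark
Reagents that add atoms: none
Why: Transfer hydrogenation by hydride conjugate addition from the dihydropyridine to the doubly activated alkene, which spares both ketones, the ester and the benzyl ethers; the new alpha centre is racemic and is flattened again in step 7.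

**Step 7**
Reactants: 10 methyl 2-(ArD-methyl)-3-oxobutanoate
Product: 11 methyl 2-(ArD-Si-methyl)-3-(trimethylsilyloxy)but-2-enoate
Conditions: Me3SiOTf (2.4 equiv), Et3N (3 equiv), Et2O, 0 °C to rt; ether layer decanted from the ammonium salt and concentrated under Ar
Reagents that add atoms: trimethylsilyl trifluoromethanesulfonate C[Si](C)(C)OS(=O)(=O)C(F)(F)F
Why: Soft enolisation with silyl triflate and a tertiary amine converts the beta-keto ester into its conjugated silyl enol ether and the aryl alkyl ketone into its silyl enol ether, so the acidic alpha-methylene of ring D is masked before strong base is used.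

**Step 8**
Reactants: 11 methyl 2-(ArD-Si-methyl)-3-(trimethylsilyloxy)but-2-enoate
Product: 12 1-methoxy-2-(ArD-Si-methyl)-1,3-bis(trimethylsilyloxy)buta-1,3-diene
Conditions: LiN(iPr)2 (commercial solution, 1.3 equiv), THF, -78 °C; Me3SiCl (1.5 equiv), -78 to 0 °C; pentane, filtration under Ar; used crude
Reagents that add atoms: chlorotrimethylsilane C[Si](C)(C)Cl
Why: Second stage of the standard Chan diene preparation, known for 2-alkyl acetoacetates, in which the amide base removes a gamma proton of the 3-silyloxy enoate and the extended enolate is silylated on the ester oxygen; the small excess of base and silyl chloride also catches any ring D ketone left from step 7.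

**Step 9**
Reactants: 13 ethoxyacetylene; 14 N,2-dimethoxy-N-methylacetamide
Product: 16 4-ethoxy-1-methoxybut-3-yn-2-one, via lithium ethoxyacetylide 15 (not isolated)
Conditions: n-BuLi (1.0 equiv), THF, -78 °C; 14, -78 to -40 °C; poured into cold sat. aq. NH4Cl; short column on neutral Al2O3
Reagents that add atoms: none
Why: Acylation of a lithium acetylide with a Weinreb amide, in which the chelated tetrahedral adduct survives until the quench so no second addition occurs, and the cold, weakly acidic quench limits both conjugate addition of the liberated amine and hydration of the ynol ether.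

**Step 10**
Reactants: 12 1-methoxy-2-(ArD-Si-methyl)-1,3-bis(trimethylsilyloxy)buta-1,3-diene; 16 4-ethoxy-1-methoxybut-3-yn-2-one
Product: 19 1-[6-ethoxy-2,4-dihydroxy-3-(ArD-methyl)phenyl]-2-methoxyethan-1-one, via cyclohexa-1,4-diene cycloadduct 17 (not isolated), via aromatised tris(trimethylsilyl) compound 18 (not isolated)
Conditions: 16 (2 equiv), toluene (1 M), Ar, rt to 60 °C; then 1 M HCl, THF, rt
Reagents that add atoms: none
Why: Proposed new method: the unsubstituted CH2 terminus of diene 12, towards which both the 3-silyloxy group and the ketene acetal push electron density, should bond to the ethoxy-bearing alkyne carbon of 16 (the acyl-vinylogous, most electrophilic carbon) to make C5-C6, and the ketene acetal carbon should bond to the acyl-bearing alkyne carbon to make C4a-C8a, either in one asynchronous (4+2) event or as a vinylogous Mukaiyama-Michael addition followed by 6-exo-trig collapse of the allenolate onto the dioxocarbenium carbon; loss of methanol from adduct 17 then aromatises the ring. The closest known reaction type is the Diels-Alder/aromatisation of 1-alkoxy-1,3-bis(silyloxy)buta-1,3-dienes with alkynoates, acetylenedicarboxylates and alkynyl ketones to resorcylates and acylresorcinols, and what is new is an alkoxy donor on the beta carbon of the ynone, which lowers its electrophilicity but reinforces the polarisation that is wanted. Ring A is the only ring closed, in the (4+2) mode, and the single sp3 centre of 17 that carries OMe and OSiMe3 (the future C8a) is racemic and disappears on aromatisation, so no stereocentre has to be controlled. The selectivity needed is regiochemical, and it rests on this matched polarisation and on the ring D-methyl group at the central diene carbon, which shuts off the (3+3) mode because that path would end at a quaternary carbon unable to aromatise. The bath is kept at or below 60 °C because ethyl ynol ethers lose ethene by a retro-ene path above about 100 °C, and the ring D silyl enol ether, much less nucleophilic than the diene, should stay a spectator until dilute acid returns the ketone and frees both phenols. The three oxygens of ring A come out distinct: a hydroxyl on C8a held by the methoxyacetyl carbonyl and flanked by the bridge carbon, a free hydroxyl on C7 and an ethyl ether on C5.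

**Step 11**
Reactants: 19 1-[6-ethoxy-2,4-dihydroxy-3-(ArD-methyl)phenyl]-2-methoxyethan-1-one
Product: 20 1-[4-(benzyloxy)-6-ethoxy-2-hydroxy-3-(ArD-methyl)phenyl]-2-methoxyethan-1-one
Conditions: BnBr (1.05 equiv), K2CO3 (1.2 equiv), acetone, reflux
Reagents that add atoms: benzyl bromide BrCc1ccccc1
Why: Chemoselective Williamson etherification, in which the hydroxyl para to the ketone is free and more acidic while the other is hydrogen-bonded to the carbonyl and shielded by the ring D-methyl group, the usual pattern for 2,4-dihydroxyaryl ketones.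

**Step 12**
Reactants: 20 1-[4-(benzyloxy)-6-ethoxy-2-hydroxy-3-(ArD-methyl)phenyl]-2-methoxyethan-1-one; 21 benzoyl chloride
Product: 22 3-(benzyloxy)-5-ethoxy-6-(methoxyacetyl)-2-(ArD-methyl)phenyl benzoate
Conditions: 21 (1.5 equiv), Et3N (2 equiv), DMAP (0.2 equiv), CH2Cl2, rt
Reagents that add atoms: none
Why: DMAP-catalysed O-acylation of the hindered, chelated phenol places ring B and C2 on the oxygen that becomes O1.

**Step 13**
Reactants: 22 3-(benzyloxy)-5-ethoxy-6-(methoxyacetyl)-2-(ArD-methyl)phenyl benzoate
Product: 23 1-[4-(benzyloxy)-6-ethoxy-2-hydroxy-3-(ArD-methyl)phenyl]-2-methoxy-3-phenylpropane-1,3-dione (racemic, labile methine; keto form drawn)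
Conditions: LiN(SiMe3)2 (2.5 equiv), THF, -78 to 0 °C; 1 M HCl
Reagents that add atoms: none
Why: Baker-Venkataraman rearrangement, in which the enolate of the methoxymethyl ketone attacks the neighbouring benzoate through a six-membered transition state to form C2-C3, whereas the reversibly formed ring D enolate has no ester within reach because no second benzoate is present.

**Step 14**
Reactants: 23 1-[4-(benzyloxy)-6-ethoxy-2-hydroxy-3-(ArD-methyl)phenyl]-2-methoxy-3-phenylpropane-1,3-dione
Product: 24 7-(benzyloxy)-5-ethoxy-3-methoxy-8-(ArD-methyl)-2-phenyl-4H-chromen-4-one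
Conditions: p-TsOH·H2O (0.1 equiv), toluene, 80 °C
Reagents that add atoms: none
Why: Acid-catalysed cyclodehydration (6-exo-trig hemiketal formation, then loss of water) closes ring C through the only free hydroxyl, and catalytic sulfonic acid in toluene is mild enough for the benzyl ethers and the diarylmethane bridge.

**Step 15**
Reactants: 24 7-(benzyloxy)-5-ethoxy-3-methoxy-8-(ArD-methyl)-2-phenyl-4H-chromen-4-one
Product: 25 8-{[2,4-dihydroxy-6-methoxy-5-methyl-3-(3-phenylpropanoyl)phenyl]methyl}-5-ethoxy-7-hydroxy-3-methoxy-2-phenyl-4H-chromen-4-one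
Conditions: H2 (1 atm), 10% Pd/C, EtOAc-MeOH, rt
Reagents that add atoms: none
Why: Hydrogenolysis of three aryl benzyl ethers, under which the tetrasubstituted C2-C3 alkene, the hindered aryl ketone and the diarylmethane are not reduced, and which is run before the Lewis acid step because benzyl ethers ortho to the ring D ketone would not survive BCl3 and would release benzyl cations next to the open C6 position.

**Step 16**
Reactants: 25 8-{[2,4-dihydroxy-6-methoxy-5-methyl-3-(3-phenylpropanoyl)phenyl]methyl}-5-ethoxy-7-hydroxy-3-methoxy-2-phenyl-4H-chromen-4-one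
Product: 26 8-{[2,4-dihydroxy-6-methoxy-5-methyl-3-(3-phenylpropanoyl)phenyl]methyl}-5,7-dihydroxy-3-methoxy-2-phenyl-4H-chromen-4-one (CNP0280022.0)
Conditions: BCl3 (6 equiv, 1 M in CH2Cl2), CH2Cl2, -20 to 0 °C; ice-cold 1 M HCl, THF (no basic wash)
Reagents that add atoms: none
Why: Chelation-directed ether cleavage, known for 5-alkoxy-3-methoxyflavones, in which BCl3 binds C4=O and the peri 5-oxygen in a six-membered chelate and chloride removes the ethyl group, while the 3-methoxy group (only a five-membered chelate) and the ring D methoxy group (para to its ketone) should remain.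

**Compound list**
1 | 2-methylbenzene-1,3,5-triol (2-methylphloroglucinol) | Cc1c(O)cc(O)cc1O | starting material
2 | 3-phenylpropanoyl chloride | O=C(Cl)CCc1ccccc1 | starting material
3 | 1-(2,4,6-trihydroxy-3-methylphenyl)-3-phenylpropan-1-one | Cc1c(O)cc(O)c(C(=O)CCc2ccccc2)c1O | intermediate
4 | 1-(2,6-dihydroxy-4-methoxy-3-methylphenyl)-3-phenylpropan-1-one | COc1cc(O)c(C(=O)CCc2ccccc2)c(O)c1C | intermediate
5 | 1-{3-[chloro(methoxy)methyl]-2,6-dihydroxy-4-methoxy-5-methylphenyl}-3-phenylpropan-1-one (racemic; titanium-bound in the flask) | COc1c(C)c(O)c(C(=O)CCc2ccccc2)c(O)c1C(Cl)OC | intermediate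
6 | 2,4-dihydroxy-6-methoxy-5-methyl-3-(3-phenylpropanoyl)benzaldehyde | COc1c(C)c(O)c(C(=O)CCc2ccccc2)c(O)c1C=O | intermediate
7 | 2,4-bis(benzyloxy)-6-methoxy-5-methyl-3-(3-phenylpropanoyl)benzaldehyde | COc1c(C)c(OCc2ccccc2)c(C(=O)CCc2ccccc2)c(OCc2ccccc2)c1C=O | intermediate
8 | methyl acetoacetate | COC(=O)CC(C)=O | starting material
9 | methyl 2-acetyl-3-(ArD)prop-2-enoate (E/Z mixture) | COC(=O)C(=Cc1c(OC)c(C)c(OCc2ccccc2)c(C(=O)CCc2ccccc2)c1OCc1ccccc1)C(C)=O | intermediate
10 | methyl 2-(ArD-methyl)-3-oxobutanoate (racemic) | COC(=O)C(Cc1c(OC)c(C)c(OCc2ccccc2)c(C(=O)CCc2ccccc2)c1OCc1ccccc1)C(C)=O | intermediate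
11 | methyl 2-(ArD-Si-methyl)-3-(trimethylsilyloxy)but-2-enoate (Z ring D enol ether; enoate geometry unassigned) | COC(=O)C(Cc1c(OC)c(C)c(OCc2ccccc2)c(/C(O[Si](C)(C)C)=C/Cc2ccccc2)c1OCc1ccccc1)=C(C)O[Si](C)(C)C | intermediate
12 | 1-methoxy-2-(ArD-Si-methyl)-1,3-bis(trimethylsilyloxy)buta-1,3-diene (Z ring D enol ether; ketene acetal geometry unassigned) | COC(O[Si](C)(C)C)=C(Cc1c(OC)c(C)c(OCc2ccccc2)c(/C(O[Si](C)(C)C)=C/Cc2ccccc2)c1OCc1ccccc1)C(O[Si](C)(C)C)=C | intermediate
13 | ethoxyacetylene | CCOC#C | starting material
14 | N,2-dimethoxy-N-methylacetamide | COCC(=O)N(C)OC | starting material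
15 | lithium ethoxyacetylide | CCOC#C[Li] | intermediate
16 | 4-ethoxy-1-methoxybut-3-yn-2-one | CCOC#CC(=O)COC | intermediate
17 | 1-[2-ethoxy-6-methoxy-5-(ArD-Si-methyl)-4,6-bis(trimethylsilyloxy)cyclohexa-1,4-dien-1-yl]-2-methoxyethan-1-one (racemic) | COCC(=O)C1=C(OCC)CC(O[Si](C)(C)C)=C(Cc2c(OC)c(C)c(OCc3ccccc3)c(/C(O[Si](C)(C)C)=C/Cc3ccccc3)c2OCc2ccccc2)C1(OC)O[Si](C)(C)C | intermediate
18 | 1-[6-ethoxy-3-(ArD-Si-methyl)-2,4-bis(trimethylsilyloxy)phenyl]-2-methoxyethan-1-one | COCC(=O)c1c(OCC)cc(O[Si](C)(C)C)c(Cc2c(OC)c(C)c(OCc3ccccc3)c(/C(O[Si](C)(C)C)=C/Cc3ccccc3)c2OCc2ccccc2)c1O[Si](C)(C)C | intermediate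
19 | 1-[6-ethoxy-2,4-dihydroxy-3-(ArD-methyl)phenyl]-2-methoxyethan-1-one | COCC(=O)c1c(OCC)cc(O)c(Cc2c(OC)c(C)c(OCc3ccccc3)c(C(=O)CCc3ccccc3)c2OCc2ccccc2)c1O | intermediate
20 | 1-[4-(benzyloxy)-6-ethoxy-2-hydroxy-3-(ArD-methyl)phenyl]-2-methoxyethan-1-one | COCC(=O)c1c(OCC)cc(OCc2ccccc2)c(Cc2c(OC)c(C)c(OCc3ccccc3)c(C(=O)CCc3ccccc3)c2OCc2ccccc2)c1O | intermediate
21 | benzoyl chloride | O=C(Cl)c1ccccc1 | starting material
22 | 3-(benzyloxy)-5-ethoxy-6-(methoxyacetyl)-2-(ArD-methyl)phenyl benzoate | COCC(=O)c1c(OCC)cc(OCc2ccccc2)c(Cc2c(OC)c(C)c(OCc3ccccc3)c(C(=O)CCc3ccccc3)c2OCc2ccccc2)c1OC(=O)c1ccccc1 | intermediate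
23 | 1-[4-(benzyloxy)-6-ethoxy-2-hydroxy-3-(ArD-methyl)phenyl]-2-methoxy-3-phenylpropane-1,3-dione (racemic, labile) | COC(C(=O)c1ccccc1)C(=O)c1c(OCC)cc(OCc2ccccc2)c(Cc2c(OC)c(C)c(OCc3ccccc3)c(C(=O)CCc3ccccc3)c2OCc2ccccc2)c1O | intermediate
24 | 7-(benzyloxy)-5-ethoxy-3-methoxy-8-(ArD-methyl)-2-phenyl-4H-chromen-4-one | CCOc1cc(OCc2ccccc2)c(Cc2c(OC)c(C)c(OCc3ccccc3)c(C(=O)CCc3ccccc3)c2OCc2ccccc2)c2oc(-c3ccccc3)c(OC)c(=O)c12 | intermediate
25 | 8-{[2,4-dihydroxy-6-methoxy-5-methyl-3-(3-phenylpropanoyl)phenyl]methyl}-5-ethoxy-7-hydroxy-3-methoxy-2-phenyl-4H-chromen-4-one | CCOc1cc(O)c(Cc2c(OC)c(C)c(O)c(C(=O)CCc3ccccc3)c2O)c2oc(-c3ccccc3)c(OC)c(=O)c12 | intermediate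
26 | 8-{[2,4-dihydroxy-6-methoxy-5-methyl-3-(3-phenylpropanoyl)phenyl]methyl}-5,7-dihydroxy-3-methoxy-2-phenyl-4H-chromen-4-one (CNP0280022.0; no stereocentre) | COc1c(C)c(O)c(C(=O)CCc2ccccc2)c(O)c1Cc1c(O)cc(O)c2c(=O)c(OC)c(-c3ccccc3)oc12 | target

**Step count**
- Total step count: 16.
- Longest linear sequence: 15 (steps 1 to 8 and 10 to 16). Step 9 is the side branch.

**Steps most likely to fail**

1. **Step 10.**
   - What may go wrong: the donor-substituted alkyne may be too weak a dienophile below the temperature at which it fragments. Protodesilylation of the crude diene, or arrest at the open-chain Michael stage, could then overtake ring closure.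
   - Fallback (known chemistry): it sets out from aldehyde 7 and returns at 19.
   - Phloroglucinol is mono-etherified (EtOH, HCl) to 5-ethoxybenzene-1,3-diol F1. This is protected (MOMCl, iPr2NEt) as 1-ethoxy-3,5-bis(methoxymethoxy)benzene F2.
   - Directed ortho metalation with n-BuLi between the two MOM ethers gives [4-ethoxy-2,6-bis(methoxymethoxy)phenyl]lithium F3.
   - Addition to 7 at -78 °C, where the aldehyde reacts ahead of the hindered ketone, gives the racemic diaryl carbinol F4.
   - Ionic hydrogenation (Et3SiH, CF3CO2H, CH2Cl2, -40 °C, cold enough to spare the ketone) gives the diarylmethane bis(MOM ether) F5. Methanolic HCl then gives 2-(ArD-methyl)-5-ethoxybenzene-1,3-diol F6.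
   - The new ring of F6 is symmetric about its C2-C5 axis, so its two open positions are equivalent.
   - Houben-Hoesch acylation with methoxyacetonitrile (ZnCl2, HCl, Et2O, 0 °C) through the ketiminium chloride F7, followed by aqueous hydrolysis, should give 19 as one regioisomer.

2. **Step 9.**
   - What may go wrong: the liberated N,O-dimethylhydroxylamine may add to the ynone at the quench, or the ynol ether may hydrate during isolation.
   - Fallback: it sets out from lithium ethoxyacetylide 15 and returns at 16.
   - Addition to methoxyacetaldehyde (THF, -78 °C) gives racemic 4-ethoxy-1-methoxybut-3-yn-2-ol F8.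
   - F8 is oxidised with activated MnO2 in CH2Cl2. These neutral conditions release no amine and avoid Meyer-Schuster rearrangement.

3. **Step 16.**
   - What may go wrong: the free tetraphenol may bind BCl3 at several sites and separate as borate complexes. Ether cleavage would then stall, and forcing it could cause loss of a methyl ether or scission of the methylene bridge.
   - Fallback: it sets out from the fully protected, soluble 24 and returns at 26, omitting step 15. It makes no new compound (F0).
   - BCl3 (8 equiv) and pentamethylbenzene (6 equiv) in CH2Cl2 at -78 °C remove the three benzyl groups as scavenged cations. Warming to 0 °C then cleaves the chelated 5-ethyl ether in the same flask.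

**Further compounds**
F1 | step 10 | 5-ethoxybenzene-1,3-diol | CCOc1cc(O)cc(O)c1
F2 | step 10 | 1-ethoxy-3,5-bis(methoxymethoxy)benzene | CCOc1cc(OCOC)cc(OCOC)c1
F3 | step 10 | [4-ethoxy-2,6-bis(methoxymethoxy)phenyl]lithium | CCOc1cc(OCOC)c([Li])c(OCOC)c1
F4 | step 10 | (ArD)[4-ethoxy-2,6-bis(methoxymethoxy)phenyl]methanol (racemic) | CCOc1cc(OCOC)c(C(O)c2c(OC)c(C)c(OCc3ccccc3)c(C(=O)CCc3ccccc3)c2OCc2ccccc2)c(OCOC)c1
F5 | step 10 | 2-(ArD-methyl)-5-ethoxy-1,3-bis(methoxymethoxy)benzene | CCOc1cc(OCOC)c(Cc2c(OC)c(C)c(OCc3ccccc3)c(C(=O)CCc3ccccc3)c2OCc2ccccc2)c(OCOC)c1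
F6 | step 10 | 2-(ArD-methyl)-5-ethoxybenzene-1,3-diol | CCOc1cc(O)c(Cc2c(OC)c(C)c(OCc3ccccc3)c(C(=O)CCc3ccccc3)c2OCc2ccccc2)c(O)c1
F7 | step 10 | 1-[6-ethoxy-2,4-dihydroxy-3-(ArD-methyl)phenyl]-2-methoxyethan-1-iminium chloride | COCC(=[NH2+])c1c(OCC)cc(O)c(Cc2c(OC)c(C)c(OCc3ccccc3)c(C(=O)CCc3ccccc3)c2OCc2ccccc2)c1O.[Cl-]
F8 | step 9 | 4-ethoxy-1-methoxybut-3-yn-2-ol (racemic) | CCOC#CC(O)COC
F0 | step 16 | none | none
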